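I started at the branch.

| flask | solid substrate | coupling partner | temperature | remark | time |
|---|---|---|---|---|---|
| south-east | 0.80 M | 1.2 equiv (fed, over 10 d) | 75 °C | run made earlier; the fed solution adds 1.0 times the starting volume |  |
| north-west | 0.80 M | 1.9 equiv (fed, over 10 d) | 86 °C | run made earlier; the fed solution adds 1.0 times the starting volume |  |
| south | 1.2 M | 2.5 equiv (fed, over 10 d) | 75 °C | run made earlier; the fed solution adds 1.0 times the starting volume |  |
| delta | 0.80 M | 2.50 equiv | 80 °C | everything together at the start, the whole solution of coupling partner included, so that from the start the volume is larger by 1.0 times the starting volume | 10 d |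
| alpha | 0.80 M | 2.50 equiv (fed, over 10 d) | 80 °C | the fed solution adds 1.0 times the starting volume | 10 d |

| run | time / d | product / % |
|---|---|---|
| south-east | 0.833 | 1 |
| south-east | 1.25 | 0 |
| south-east | 1.67 | 2 |
| south-east | 3.00 | 1 |
| south-east | 4.00 | 0 |
| south-east | 6.00 | 4 |
| south-east | 10.0 | 3 |
| north-west | 1.25 | 0 |
| north-west | 3.00 | 1 |
| north-west | 4.00 | 7 |
| north-west | 6.00 | 9 |
| north-west | 8.00 | 10 |
| north-west | 10.0 | 11 |
| south | 2.08 | 1 |
| south | 4.00 | 1 |
| south | 6.00 | 9 |
| south | 8.00 | 11 |
| south | 10.0 | 11 |

(each reading ± 1.5 percentage points)

- amounts are per litre of the starting volume; all of the dose is in the solution fed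
- solid substrate is a solid; its amount is given per volume of the solution
- what may be going on: coupling partner + intermediate C <-> intermediate E; intermediate B <-> intermediate D; starting material <-> intermediate A; intermediate C -> product; intermediate A -> intermediate B; solid substrate <-> starting material; starting material + coupling partner -> intermediate C
- at the start none of the solid substrate is in solution
- what has only dissolved of solid substrate counts as not reacted

* the winner by amount of product, in percent of the solid substrate charged; "neither" if no more than 2 percentage points parts them (delta / alpha / neither)
* how much product is there at the end, in percent of the solid substrate charged: delta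
* how much product is there at the end, in percent of the solid substrate charged: alpha

I built the flask up one step at a time. With the main step alone, starting material and coupling partner give intermediate C and then product. The solid substrate is the limiting reagent at 2.50 equiv of partner, so its charge is the ceiling on product in delta and in alpha, but that says nothing of how near to the ceiling either flask comes in 10 d.

Then I added the drain through intermediate A. Capture goes with c(starting material) times c(coupling partner), and the drain goes with c(starting material). Dividing one rate by the other removes c(starting material) and time, and leaves a selectivity factor:

product made / material drained = c(coupling partner) / c_even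

The even concentration, the partner concentration at which capture and drain run equally fast, is what I read from the readings. The north-west run, with partner averaged over its feed at 0.466 M, gave 11 % product at the end. Treating that run as finished, I got

c_even = 3.77 M

This is a reading with its scatter. The cooler south run, read the same way, gives 7.45 M, more than the north-west value, so my figure for 80 °C may be low.

Last came the way the partner goes in, with intermediates D and E set aside. Delta holds 1.00 M from the start, and alpha averages 0.614 M, less than delta. With share = c(coupling partner) / (c(coupling partner) + c_even), I reckoned

delta 20.9 %, alpha 14.0 %

The forecast said delta, with 24 % for delta and 12 % for alpha, on the ground that “Capture therefore competes better against the unimolecular drain”. It stood further apart than my pair.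

The flasks gave 22.3 % in delta and 11.8 % in alpha, so delta won. Intermediate E stood at 0.162 % in delta at 10.0 d, and taking that step away makes next to no difference to delta's product. My c_even came out 1.4 percentage points short for delta and 2.2 points over for alpha.

    coupling partner + intermediate C ⇌ intermediate E (K = 1.10 /M, k = 7.36 × 10⁻⁶ /M/min, Ea = 89.0 kJ/mol, ΔH = −21.0 kJ/mol)
    intermediate B ⇌ intermediate D (K = 0.560, k = 2.49 × 10⁻⁴ /min, Ea = 124 kJ/mol, ΔH = −19.0 kJ/mol)
    starting material ⇌ intermediate A (K = 0.220, k = 5.36 × 10⁻⁴ /min, Ea = 126 kJ/mol, ΔH = −86.0 kJ/mol)
    intermediate C → product (k = 9.05 × 10⁻⁴ /min, Ea = 119 kJ/mol)
    intermediate A → intermediate B (k = 8.18 × 10⁻⁴ /min, Ea = 119 kJ/mol)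
    solid substrate ⇌ starting material, rate k6*(cs6 - [starting material]) while solid is left; crystals form when [starting material] > cs6 (solubility = 0.490 M, k = 0.00518 /min)
    starting material + coupling partner → intermediate C (k = 4.86 × 10⁻⁵ /M/min, Ea = 100 kJ/mol)
    (constants at 80 °C)

Delta with 0.48 M of solid substrate, at the same equivalents, holds 0.600 M of partner, so c_even gives 13.7 %. That flask gave 14.7 %.

Readings and results were generated by integration with made-up constants; noise was put on by code.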